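Ring A is disconnected across the two bonds that join the butyryl-bearing carbon to one phenol carbon and the bridge-bearing carbon to the other. A cyclobutenone–siloxyalkyne benzannulation makes both bonds and closes the hexasubstituted ring in one operation. It exploits the three mutually meta oxygens of ring A (one OMe, two OH flanking the acyl carbon), which arrive already differentiated: the cyclobutenone carbonyl carbon becomes a free phenol carbon, its methoxy carbon the anisole carbon, the alkyne siloxy carbon the second phenol carbon. The precursor is a 3-methoxycyclobut-2-enone whose C2 carries the CH2 bridge and the O-methylated acetylfilicinic acid ring B; its partner is a siloxyalkyne bearing the butyryl group as a dioxolane.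

Key step: step 7

Remark (assumption): ring B is drawn and named throughout as the cross-conjugated 3,5-dioxygenated cyclohexa-2,5-dien-1-one; positional isomers of its two enol ethers, should step 4 also form them, have the same skeleton and converge in step 8.

Design note: the butyryl carbonyl is carried through the key step as a dioxolane, which keeps the alkyne unconjugated and removes any late oxidation of a benzylic alcohol on a free phloroglucinol ring. In what follows, RB denotes the (5-acetyl-2,4-dimethoxy-3,3-dimethyl-6-oxocyclohexa-1,4-dien-1-yl)methyl group.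

Step 1
Reactants: 1 2,4,6-trihydroxyacetophenone
Product: 2 acetylfilicinic acid (2-acetyl-3,5-dihydroxy-4,4-dimethylcyclohexa-2,5-dien-1-one)
Conditions: MeI (2.2 equiv), NaOMe (3 equiv), MeOH, 0 °C → rt
Reagents that add atoms: iodomethane, CI
Why: Dearomatising double C-methylation, in which the phloroglucinol polyanion is alkylated twice at one ring carbon, is the known route from acylphloroglucinols to acylfilicinic acids, and the limited amount of MeI should keep tri- and tetramethylation low.

Step 2
Reactants: 3 3-ethoxycyclobut-2-en-1-one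
Product: 4 cyclobutane-1,3-dione (present largely as 3-hydroxycyclobut-2-en-1-one)
Conditions: 2 M aq HCl, rt; concentrate cold, use at once
Reagents that add atoms: water, O
Why: Acid-catalysed hydrolysis of a vinylogous ester (addition of water at C3, loss of ethanol) should give the strongly acidic dione, which is taken on directly because it does not keep.

Step 3
Reactants: 2 acetylfilicinic acid; 4 cyclobutane-1,3-dione (2 equiv)
Product: 7 2-acetyl-3,5-dihydroxy-6-[(2-hydroxy-4-oxocyclobut-1-en-1-yl)methyl]-4,4-dimethylcyclohexa-2,5-dien-1-one, via Mannich base 5 (not isolated), via methylene trione 6 (not isolated)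
Conditions: Me2N+=CH2 I− (1.0 equiv), NaOAc (2 equiv), MeCN, rt; then 4, 60 °C; 1 M HCl work-up
Reagents that add atoms: N,N-dimethylmethylideneammonium iodide (Eschenmoser's salt), C=[N+](C)C.[I-]
Why: A Mannich reaction at the only ring CH of 2 gives 5, which on warming loses dimethylamine to the quinone-methide-like acceptor 6 that the enol of 4 captures at C2 by Michael addition; forming the electrophile on one partner before the other is added is the usual way to suppress symmetrical methylene-bridged dimers.

Step 4
Reactants: 7 the methylene-bridged tris-enol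
Product: 8 2-acetyl-3,5-dimethoxy-6-[(2-methoxy-4-oxocyclobut-1-en-1-yl)methyl]-4,4-dimethylcyclohexa-2,5-dien-1-one (equally: 3-methoxy-2-RB-cyclobut-2-en-1-one)
Conditions: Me3SiCHN2 (5 equiv), PhMe/MeOH 4:1, 0 °C → rt; AcOH quench
Reagents that add atoms: trimethylsilyldiazomethane, C[Si](C)(C)C=[N+]=[N-]
Why: Diazoalkane O-methylation runs by proton transfer from each strongly acidic enol followed by alkylation on oxygen, so it should avoid the C-methylation seen with MeI and base, and the symmetrical cyclobutanedione unit can give only one 3-methoxycyclobutenone.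

Step 5
Reactants: 9 ethyl 2-oxopentanoate
Product: 10 ethyl 2-propyl-1,3-dioxolane-2-carboxylate
Conditions: Me3SiOCH2CH2OSiMe3 (1.3 equiv), Me3SiOTf (5 mol%), CH2Cl2, −78 → 0 °C; pyridine quench
Reagents that add atoms: 1,2-bis(trimethylsilyloxy)ethane, C[Si](C)(C)OCCO[Si](C)(C)C
Why: Noyori ketalisation converts the electrophilic ketone of the α-keto ester into the dioxolane under aprotic conditions that avoid transesterification of the ethyl ester.

Step 6
Reactants: 10 ethyl 2-propyl-1,3-dioxolane-2-carboxylate
Product: 12 triisopropyl{[(2-propyl-1,3-dioxolan-2-yl)ethynyl]oxy}silane, via lithium ynolate 11 (not isolated)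
Conditions: CH2Br2, lithium 2,2,6,6-tetramethylpiperidide, THF, −78 °C; 10; LiN(SiMe3)2; n-BuLi, −78 °C → rt; i-Pr3SiCl, −78 °C → rt
Reagents that add atoms: dibromomethane, BrCBr; chlorotriisopropylsilane, CC(C)[Si](Cl)(C(C)C)C(C)C
Why: Kowalski ynolate synthesis, in which addition of dibromomethyllithium to the ester, enolisation, bromine–lithium exchange and 1,2-shift of the ketal-bearing carbon give ynolate 11, which the bulky silyl chloride should trap on oxygen.

Step 7
Reactants: 8 3-methoxy-2-RB-cyclobut-2-en-1-one; 12 the siloxyalkyne (1.5 equiv)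
Product: 17 2-acetyl-6-{[4-hydroxy-6-methoxy-3-(2-propyl-1,3-dioxolan-2-yl)-2-(triisopropylsilyloxy)phenyl]methyl}-3,5-dimethoxy-4,4-dimethylcyclohexa-2,5-dien-1-one, via vinylketene 13 (not isolated), via vinylcyclobutenone 14 (not isolated), via dienylketene 15 (not isolated), via cyclohexadienone 16 (not isolated)
Conditions: PhMe (0.3 M), 80 → 110 °C, sealed tube, Ar
Reagents that add atoms: none
Why: Heating opens the cyclobutenone by 4π electrocyclic cleavage of its C1–C4 bond to vinylketene 13, whose ketene carbon is attacked by the alkyne carbon remote from the siloxy group, so a [2+2] cycloaddition gives 14; 4π opening of 14 to dienylketene 15, 6π electrocyclisation to 16 and enol tautomerisation then deliver the phenol. This is the cyclobutenone–siloxyalkyne (Danheiser) benzannulation, established for alkyl-substituted cyclobutenones and applied here to a vinylogous-ester cyclobutenone with a functionalised side chain, which is the untested element and may call for the upper end of the temperature range. Ring A is closed by a thermal 6π electrocyclisation between the ketene carbon and the terminal CH2 of the methoxyvinyl group, followed by aromatisation. No stereocentre remains, since the quaternary centre of racemic 14 is lost on ring opening. The selectivity needed is the orientation of the ketene–alkyne union, and the polarisation of the ynol ether (carbon β to oxygen nucleophilic, central ketene carbon electrophilic) secures it, placing the ketal-bearing carbon between the new free phenol and the silyloxy carbon and the bridge carbon between the silyloxy and methoxy carbons. Chemoselectivity rests on a precursor without acidic OH groups (ring B fully O-methylated), which could otherwise protonate the alkyne or add to the ketene, and on the dioxolane, which leaves the alkyne electron-rich.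

Step 8
Reactants: 17 the benzannulation product
Product: 18 2-acetyl-6-{[3-butanoyl-4-hydroxy-6-methoxy-2-(triisopropylsilyloxy)phenyl]methyl}-3,5-dihydroxy-4,4-dimethylcyclohexa-2,5-dien-1-one
Conditions: 2 M aq HCl, THF, 45 °C
Reagents that add atoms: water, O
Why: Aqueous acid hydrolyses the aryl ketone ketal (through an oxocarbenium ion stabilised by the electron-rich ring) and the two vinylogous methyl esters of ring B by addition–elimination, while the aryl methyl ether and the hindered aryl silyl ether should persist, the latter keeping the phenol next to the bridge from closing a pyran ring onto ring B.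

Step 9
Reactants: 18 the triisopropylsilyl ether of the target
Product: 19 2-acetyl-6-[(3-butanoyl-2,4-dihydroxy-6-methoxyphenyl)methyl]-3,5-dihydroxy-4,4-dimethylcyclohexa-2,5-dien-1-one (target, CNP0378451.0)
Conditions: Bu4NF/AcOH (1:1, 4 equiv), THF, 0 °C → rt; pH 2 work-up
Reagents that add atoms: none
Why: Fluoride cleaves the aryl silyl ether through a pentacoordinate silicate with the phenoxide as leaving group, and the acetic acid buffer should protect the base-sensitive methylene-bridged triketone from anionic bridge cleavage.

Compound list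
1 | 2,4,6-trihydroxyacetophenone | CC(=O)c1c(O)cc(O)cc1O | starting material
2 | acetylfilicinic acid (2-acetyl-3,5-dihydroxy-4,4-dimethylcyclohexa-2,5-dien-1-one) | CC(=O)C1=C(O)C(C)(C)C(O)=CC1=O | intermediate
3 | 3-ethoxycyclobut-2-en-1-one | CCOC1=CC(=O)C1 | starting material
4 | cyclobutane-1,3-dione | O=C1CC(=O)C1 | intermediate
5 | Mannich base, 2-acetyl-6-[(dimethylamino)methyl]-3,5-dihydroxy-4,4-dimethylcyclohexa-2,5-dien-1-one | CC(=O)C1=C(O)C(C)(C)C(O)=C(CN(C)C)C1=O | intermediate (not isolated)
6 | methylene trione, 2-acetyl-3-hydroxy-4,4-dimethyl-6-methylidenecyclohex-2-ene-1,5-dione | CC(=O)C1=C(O)C(C)(C)C(=O)C(=C)C1=O | intermediate (not isolated)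
7 | 2-acetyl-3,5-dihydroxy-6-[(2-hydroxy-4-oxocyclobut-1-en-1-yl)methyl]-4,4-dimethylcyclohexa-2,5-dien-1-one | CC(=O)C1=C(O)C(C)(C)C(O)=C(CC2=C(O)CC2=O)C1=O | intermediate
8 | 2-acetyl-3,5-dimethoxy-6-[(2-methoxy-4-oxocyclobut-1-en-1-yl)methyl]-4,4-dimethylcyclohexa-2,5-dien-1-one | COC1=C(CC2=C(OC)C(C)(C)C(OC)=C(C(C)=O)C2=O)C(=O)C1 | intermediate
9 | ethyl 2-oxopentanoate | CCCC(=O)C(=O)OCC | starting material
10 | ethyl 2-propyl-1,3-dioxolane-2-carboxylate | CCCC1(OCCO1)C(=O)OCC | intermediate
11 | lithium 2-(2-propyl-1,3-dioxolan-2-yl)ethynolate | CCCC1(OCCO1)C#C[O-].[Li+] | intermediate (not isolated)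
12 | triisopropyl{[(2-propyl-1,3-dioxolan-2-yl)ethynyl]oxy}silane | CCCC1(OCCO1)C#CO[Si](C(C)C)(C(C)C)C(C)C | intermediate
13 | vinylketene, 3-methoxy-2-RB-buta-1,3-dien-1-one | O=C=C(CC1=C(OC)C(C)(C)C(OC)=C(C(C)=O)C1=O)C(OC)=C | intermediate (not isolated)
14 | vinylcyclobutenone (racemic), 4-(1-methoxyethenyl)-4-RB-2-(2-propyl-1,3-dioxolan-2-yl)-3-(triisopropylsilyloxy)cyclobut-2-en-1-one | O=C1C(C2(CCC)OCCO2)=C(O[Si](C(C)C)(C(C)C)C(C)C)C1(CC3=C(OC)C(C)(C)C(OC)=C(C(C)=O)C3=O)C(OC)=C | intermediate (not isolated)
15 | dienylketene, 5-methoxy-4-RB-2-(2-propyl-1,3-dioxolan-2-yl)-3-(triisopropylsilyloxy)hexa-1,3,5-trien-1-one, ketenyl and methoxyvinyl groups cis on the central double bond | O=C=C(C1(CCC)OCCO1)/C(O[Si](C(C)C)(C(C)C)C(C)C)=C(/CC2=C(OC)C(C)(C)C(OC)=C(C(C)=O)C2=O)C(OC)=C | intermediate (not isolated)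
16 | cyclohexadienone, 5-methoxy-4-RB-2-(2-propyl-1,3-dioxolan-2-yl)-3-(triisopropylsilyloxy)cyclohexa-2,4-dien-1-one | O=C1CC(OC)=C(CC2=C(OC)C(C)(C)C(OC)=C(C(C)=O)C2=O)C(O[Si](C(C)C)(C(C)C)C(C)C)=C1C3(CCC)OCCO3 | intermediate (not isolated)
17 | 2-acetyl-6-{[4-hydroxy-6-methoxy-3-(2-propyl-1,3-dioxolan-2-yl)-2-(triisopropylsilyloxy)phenyl]methyl}-3,5-dimethoxy-4,4-dimethylcyclohexa-2,5-dien-1-one | CCCC3(OCCO3)c1c(O)cc(OC)c(CC2=C(OC)C(C)(C)C(OC)=C(C(C)=O)C2=O)c1O[Si](C(C)C)(C(C)C)C(C)C | intermediate
18 | 2-acetyl-6-{[3-butanoyl-4-hydroxy-6-methoxy-2-(triisopropylsilyloxy)phenyl]methyl}-3,5-dihydroxy-4,4-dimethylcyclohexa-2,5-dien-1-one | CCCC(=O)c1c(O)cc(OC)c(CC2=C(O)C(C)(C)C(O)=C(C(C)=O)C2=O)c1O[Si](C(C)C)(C(C)C)C(C)C | intermediate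
19 | 2-acetyl-6-[(3-butanoyl-2,4-dihydroxy-6-methoxyphenyl)methyl]-3,5-dihydroxy-4,4-dimethylcyclohexa-2,5-dien-1-one | CCCC(=O)c1c(O)cc(OC)c(CC2=C(O)C(C)(C)C(O)=C(C(C)=O)C2=O)c1O | target

Total step count: 9. Longest linear sequence: 6 steps (steps 1, 3, 4, 7, 8, 9).

Steps most likely to fail

Step 7. The vinylogous-ester stabilisation of the four-membered ring may slow its electrocyclic opening so much that the siloxyalkyne degrades, or the ketene is consumed by the phenolic product, before productive cycloaddition occurs. The fallback gives up the benzannulation and forms the bond between ring A and the bridge by the classical union of two preformed rings. It sets out from 2. Commercial 2,4,6-trihydroxybutyrophenone F1 is O-methylated at its most acidic, non-chelated para hydroxyl (Me2SO4, 1 equiv, K2CO3, acetone) to 2,6-dihydroxy-4-methoxybutyrophenone F2. Compound 2 is converted into Mannich base 5 as in step 3 and warmed with an excess of F2 in MeCN. The two free ring positions of F2 are equivalent, so C-alkylation by methylene trione 6 can give only the required substitution pattern, and the route is rejoined at 19.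

Step 3. Symmetrical coupling (two molecules of 2, or two of 4, joined through the methylene) and amine-induced opening of the strained dione may compete with the mixed union. The fallback replaces the Mannich base by an isolable, amine-free sulfone and sets out from 2. Sulfonylmethylation with aqueous formaldehyde and sodium 4-methylbenzenesulfinate in aqueous formic acid gives 2-acetyl-3,5-dihydroxy-4,4-dimethyl-6-{[(4-methylphenyl)sulfonyl]methyl}cyclohexa-2,5-dien-1-one F3. Treating purified F3 with 4 and NaHCO3 in aqueous MeCN at rt eliminates sulfinate to 6, which is trapped by 4, and the route is rejoined at 7.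

Step 6. Material may be lost in the multistage organolithium sequence through incomplete 1,2-shift of the bulky ketal carbon, silylation on carbon instead of oxygen, or decomposition of the siloxyalkyne during isolation. The fallback reaches the same ynolate by oxidation of a terminal alkyne and sets out from 10. Reduction with i-Bu2AlH at −78 °C gives 2-propyl-1,3-dioxolane-2-carbaldehyde F4. Ohira–Bestmann alkynylation (dimethyl (1-diazo-2-oxopropyl)phosphonate, K2CO3, MeOH) gives 2-ethynyl-2-propyl-1,3-dioxolane F5. Deprotonation with LiN(SiMe3)2 and oxidation of the acetylide with t-BuOOLi in THF (−78 → 0 °C) gives ynolate 11, which is trapped with i-Pr3SiOTf, and the route is rejoined at 12.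

Further compounds
F1 | step 7 | 2,4,6-trihydroxybutyrophenone | CCCC(=O)c1c(O)cc(O)cc1O
F2 | step 7 | 2,6-dihydroxy-4-methoxybutyrophenone | CCCC(=O)c1c(O)cc(OC)cc1O
F3 | step 3 | 2-acetyl-3,5-dihydroxy-4,4-dimethyl-6-{[(4-methylphenyl)sulfonyl]methyl}cyclohexa-2,5-dien-1-one | CC(=O)C1=C(O)C(C)(C)C(O)=C(CS(=O)(=O)c2ccc(C)cc2)C1=O
F4 | step 6 | 2-propyl-1,3-dioxolane-2-carbaldehyde | CCCC1(OCCO1)C=O
F5 | step 6 | 2-ethynyl-2-propyl-1,3-dioxolane | CCCC1(OCCO1)C#C
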